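Ring A is taken not from a phenol but from a quinone. The para pair C5–O/C8–O of ring A is read as the two carbonyls of 2-hydroxy-6-methoxy-1,4-benzoquinone, whose enol edge C8a(OH)=C4a(H) acts as a C,O two-atom partner. The key step joins this edge to an aroyl(methoxy)ketene that carries C4, C3–OMe, C2 and ring B. One operation forms C4–C4a and O1–C2, closes the γ-pyrone ring C and fixes the 5,8-dioxy-7-methoxy pattern with no ring-A protecting group. Its precursors are a one-step derivative of symmetric 2,6-dimethoxybenzoquinone and a β-keto ester; one hydrogenation then finishes the target.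

Key step: step 3

Remark 1: the target SMILES holds no stereocentre, stereogenic axis or stereogenic double bond, so the compound is achiral and no enantioselective step is needed.
Remark 2: atoms of the product are named by flavone numbering (O1, C2, C3, C4, C4a, C5–C8, C8a), and atoms of 2 by quinone numbering where this is stated.
Remark 3: conjugate bases formed in the flask (enolates, phenolates, quinonolates) count as the ionised form of the numbered compound and carry no number of their own.

Step 1
Reactants: 1 2,6-dimethoxy-1,4-benzoquinone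
Product: 2 2-hydroxy-6-methoxy-1,4-benzoquinone
Conditions: aq NaOH (1.1 equiv), THF, 0 °C to rt, N2; then 1 M HCl
Reagents that add atoms: sodium hydroxide, [Na+].[OH-]
Why: Nucleophilic vinylic substitution (addition–elimination) of hydroxide at the vinylogous ester MeO–C2=C3–C4=O should replace one of the two equivalent methoxy groups, and the electron-rich quinonolate that forms should resist a second substitution.

Step 2
Reactants: 3 methyl 3,4,5-tris(benzyloxy)benzoate; 4 tert-butyl methoxyacetate
Product: 5 tert-butyl 2-methoxy-3-oxo-3-[3,4,5-tris(benzyloxy)phenyl]propanoate (racemic)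
Conditions: 4 (2.2 equiv), LDA (2.3 equiv), THF, −78 °C; then 3, −78 to 0 °C; cold 1 M HCl
Reagents that add atoms: none
Why: In this crossed Claisen condensation 3 cannot enolise, the tert-butyl ester of 4 resists self-condensation and deprotonation of 5 by the excess base drives the equilibrium, while the new α-stereocentre is labile (5 is racemic) and is erased in step 3.

Step 3
Reactants: 2 2-hydroxy-6-methoxy-1,4-benzoquinone; 5 tert-butyl 2-methoxy-3-oxo-3-[3,4,5-tris(benzyloxy)phenyl]propanoate
Product: 8 3,7-dimethoxy-2-[3,4,5-tris(benzyloxy)phenyl]-4H-chromene-4,5,8-trione, via aroyl(methoxy)ketene 6 (not isolated), via C-acylated hydroxyquinone 7 (not isolated)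
Conditions: 5 (1.5 equiv), DMAP (10 mol %), 4 Å MS, PhCl, 130 °C, N2 stream; then p-TsOH (20 mol %), 80 °C
Reagents that add atoms: none
Why: Proposed new method: on heating, 5 should lose tert-butanol through its enol (retro-ene) to give the aroyl(methoxy)ketene 6, whose ketene carbon (future C4) is attacked by C3 of 2 (future C4a), the β-carbon of the vinylogous acid HO–C2=C3–C4=O, to give the chelated triketone 7, while acylation at the enol oxygen only makes a vinylogous anhydride that heat or DMAP turns back into an acyl donor. The closest known reaction types are the γ-pyrone synthesis from acylketenes and enol ethers (hetero-Diels–Alder, then loss of ROH), the thermal Mentzer condensation of phenols with β-keto esters, and the DMAP-mediated O-to-C acyl transfer of cyclic 1,3-diones and 4-hydroxycoumarins, which are enolates of the same type as that of 2; new is the hydroxyquinone as the C,O partner. Ring C closes by 6-exo-trig attack of the C8a–OH of 7 on the aroyl carbonyl (future C2) and acid-catalysed loss of water from the hemiketal, which makes the closure irreversible. No stereocentre is formed, and the labile one of 5 and 7 becomes the sp2 carbon C3. Site selectivity for C3 over C5 of 2 is needed and is secured because only the C2–OH edge can ionise to an enolate, whereas the C6–OMe edge stays a neutral vinylogous ester that survives as the 7-OMe group, and 8 has no enol left for a second annulation. Closure on the para-quinone (O on C8a) rather than through the 4-hydroxy-1,2-quinone tautomer (O on C5, which would lead to the 5,6-dioxy series) is also needed and is secured by the dominant 2-hydroxy-1,4-quinone tautomer, whose OH is chelated to the C4 carbonyl next to the side chain, and by the reversible hemiketal stage, which lets the more stable para-quinone win.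

Step 4
Reactants: 8 3,7-dimethoxy-2-[3,4,5-tris(benzyloxy)phenyl]-4H-chromene-4,5,8-trione
Product: 10 5,8,3',4',5'-pentahydroxy-3,7-dimethoxyflavone, via tribenzyl flavone hydroquinone 9 (not isolated)
Conditions: H2 (1 atm), 10% Pd/C, THF–MeOH, rt; filtration and concentration under Ar
Reagents that add atoms: none
Why: Catalytic hydrogenation should reduce the quinone at once to 9 and then cleave the three benzyl aryl ethers by hydrogenolysis, while the methyl ethers and the tetrasubstituted vinylogous-ester C2=C3 bond of the flavone are inert at 1 atm.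

Compound list
1 | 2,6-dimethoxy-1,4-benzoquinone | COC1=CC(=O)C=C(OC)C1=O | starting material
2 | 2-hydroxy-6-methoxy-1,4-benzoquinone | COC1=CC(=O)C=C(O)C1=O | intermediate
3 | methyl 3,4,5-tris(benzyloxy)benzoate | COC(=O)c1cc(OCc2ccccc2)c(OCc2ccccc2)c(OCc2ccccc2)c1 | starting material
4 | tert-butyl methoxyacetate | COCC(=O)OC(C)(C)C | starting material
5 | tert-butyl 2-methoxy-3-oxo-3-[3,4,5-tris(benzyloxy)phenyl]propanoate (racemic, labile centre) | COC(C(=O)OC(C)(C)C)C(=O)c1cc(OCc2ccccc2)c(OCc2ccccc2)c(OCc2ccccc2)c1 | intermediate
6 | 2-methoxy-3-[3,4,5-tris(benzyloxy)phenyl]prop-1-ene-1,3-dione (aroyl(methoxy)ketene, not isolated) | COC(=C=O)C(=O)c1cc(OCc2ccccc2)c(OCc2ccccc2)c(OCc2ccccc2)c1 | intermediate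
7 | 2-hydroxy-6-methoxy-3-{2-methoxy-3-oxo-3-[3,4,5-tris(benzyloxy)phenyl]propanoyl}-1,4-benzoquinone (racemic, labile centre, not isolated) | COC1=CC(=O)C(C(=O)C(OC)C(=O)c2cc(OCc3ccccc3)c(OCc3ccccc3)c(OCc3ccccc3)c2)=C(O)C1=O | intermediate
8 | 3,7-dimethoxy-2-[3,4,5-tris(benzyloxy)phenyl]-4H-chromene-4,5,8-trione (flavone-5,8-quinone) | COC1=CC(=O)C2=C(C1=O)OC(=C(OC)C2=O)c1cc(OCc2ccccc2)c(OCc2ccccc2)c(OCc2ccccc2)c1 | intermediate
9 | 5,8-dihydroxy-3,7-dimethoxy-2-[3,4,5-tris(benzyloxy)phenyl]-4H-chromen-4-one (not isolated) | COc1cc(O)c2c(=O)c(OC)c(-c3cc(OCc4ccccc4)c(OCc4ccccc4)c(OCc4ccccc4)c3)oc2c1O | intermediate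
10 | 5,8-dihydroxy-3,7-dimethoxy-2-(3,4,5-trihydroxyphenyl)-4H-chromen-4-one (5,8,3',4',5'-pentahydroxy-3,7-dimethoxyflavone, achiral) | COc1cc(O)c2c(=O)c(OC)c(-c3cc(O)c(O)c(O)c3)oc2c1O | target

Total step count: 4
Longest linear sequence: 3 steps (step 1 or step 2, then steps 3 and 4)

Steps most likely to fail

Step 3 (bears the label).
- What may go wrong: acyl transfer may stop at the enol oxygen. The water set free by ring closure may hydrolyse and decarboxylate the ketene precursor. The hydroxyquinone may decay thermally before it is acylated. Ring closure may run through the ortho-quinone tautomer.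
- Fallback (known chemistry): ring A comes from a phenol and C8 is oxygenated late. It sets out from 5 and comes back at 9.
- 5 is condensed thermally with commercial phloroglucinol (Mentzer pyrone synthesis, Ph2O, about 180 °C) to 5,7-dihydroxy-3-methoxy-2-[3,4,5-tris(benzyloxy)phenyl]-4H-chromen-4-one F1.
- The non-chelated 7-OH is methylated selectively (MeI, 1.0 equiv, K2CO3, acetone) to 5-hydroxy-3,7-dimethoxy-2-[3,4,5-tris(benzyloxy)phenyl]-4H-chromen-4-one F2.
- Elbs persulfate oxidation (K2S2O8, aq KOH–pyridine, rt) attacks para to the 5-phenolate and gives potassium 5-hydroxy-3,7-dimethoxy-4-oxo-2-[3,4,5-tris(benzyloxy)phenyl]-4H-chromen-8-yl sulfate F3.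
- Warm dilute HCl hydrolyses F3 to 9, which is then isolated and submitted to the conditions of step 4.

Step 1.
- What may go wrong: hydrolysis may go on to the second methoxy group. The hydroxyquinone may self-condense or degrade under base in the alkaline medium.
- Fallback: a redox detour that avoids base at the quinone level. It sets out from 1 and comes back at 2.
- 1 is reduced (Na2S2O4, H2O–EtOAc) to 2,6-dimethoxybenzene-1,4-diol F4.
- Chelation-directed mono-demethylation next to the flanked 1-OH (AlCl3, pyridine, CH2Cl2, reflux) is the known behaviour of 2,6-dimethoxyphenols, which stops at the aluminium catecholate. It gives 6-methoxybenzene-1,2,4-triol F5.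
- Mild oxidation (Ag2O, Et2O, or air at about pH 6) gives 2.

Step 4.
- What may go wrong: the hydroquinone and pyrogallol units of the product may autoxidise during filtration and concentration. Cleavage of the flanked 4'-benzyl ether may be incomplete. The C2=C3 bond may be slowly saturated on long exposure.
- Fallback: quinone reduction is separated from deprotection, and the last step is a non-reductive solvolysis. It sets out from 8 and comes back at 10.
- 8 is reductively acetylated (Zn, Ac2O, NaOAc) to the air-stable 3,7-dimethoxy-4-oxo-2-[3,4,5-tris(benzyloxy)phenyl]-4H-chromene-5,8-diyl diacetate F6.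
- Hydrogenolysis (H2, Pd/C, EtOAc) gives 3,7-dimethoxy-4-oxo-2-(3,4,5-trihydroxyphenyl)-4H-chromene-5,8-diyl diacetate F7.
- Acid methanolysis (HCl, MeOH, Ar) removes the two acetates and gives 10.

Further compounds
F1 | step 3 | 5,7-dihydroxy-3-methoxy-2-[3,4,5-tris(benzyloxy)phenyl]-4H-chromen-4-one | COc1c(-c2cc(OCc3ccccc3)c(OCc3ccccc3)c(OCc3ccccc3)c2)oc2cc(O)cc(O)c2c1=O
F2 | step 3 | 5-hydroxy-3,7-dimethoxy-2-[3,4,5-tris(benzyloxy)phenyl]-4H-chromen-4-one | COc1cc(O)c2c(=O)c(OC)c(-c3cc(OCc4ccccc4)c(OCc4ccccc4)c(OCc4ccccc4)c3)oc2c1
F3 | step 3 | potassium 5-hydroxy-3,7-dimethoxy-4-oxo-2-[3,4,5-tris(benzyloxy)phenyl]-4H-chromen-8-yl sulfate | COc1cc(O)c2c(=O)c(OC)c(-c3cc(OCc4ccccc4)c(OCc4ccccc4)c(OCc4ccccc4)c3)oc2c1OS(=O)(=O)[O-].[K+]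
F4 | step 1 | 2,6-dimethoxybenzene-1,4-diol | COc1cc(O)cc(OC)c1O
F5 | step 1 | 6-methoxybenzene-1,2,4-triol | COc1cc(O)cc(O)c1O
F6 | step 4 | 3,7-dimethoxy-4-oxo-2-[3,4,5-tris(benzyloxy)phenyl]-4H-chromene-5,8-diyl diacetate | COc1cc(OC(C)=O)c2c(=O)c(OC)c(-c3cc(OCc4ccccc4)c(OCc4ccccc4)c(OCc4ccccc4)c3)oc2c1OC(C)=O
F7 | step 4 | 3,7-dimethoxy-4-oxo-2-(3,4,5-trihydroxyphenyl)-4H-chromene-5,8-diyl diacetate | COc1cc(OC(C)=O)c2c(=O)c(OC)c(-c3cc(O)c(O)c(O)c3)oc2c1OC(C)=O
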